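**Atom labels and assumptions**

- Labels: ring carbons are C1a (the ring CH=), C2 (CMe2), C3 (CHMe), C4, C5 and C6 (the ring sp2 carbon that carries the chain). The chain runs C7(H)(CH3)–C8H2–C9H2–C10(CH3)(vinyl)–C11H=C12H–C13(H)(CH3)–C14H2–C15H2–C16(H)(CH3)–C17(=CH2)–C18H2–C19H2–C20(H)(CH3)–C21(=CH2)–C22H3. The SMILES was read as 3R, 7R, 10S, 11E, 13S, 16R, 20R.
- Assumption: (E)-but-2-en-1-yl methyl carbonate and (E)-but-2-en-1-yl diethyl phosphate, each one step from commercial (E)-but-2-en-1-ol, are used as reagents. (R)-β-Citronellene is taken as commercial in high enantiomeric purity.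
- Remark: the C6 epimers of 6 and the epoxide epimers of 16 are not separated, because these centres are removed in the next operation.

## The problem

The target is a C34 hydrocarbon with no heteroatom. A 3,3,4-trimethylcyclohexene (C1a, C2–C6) carries at C6 a branched chain with four further alkenes. There are six stereocentres (C3, C7, C10, C13, C16, C20), and no two are adjacent, so ordinary 1,2- or 1,3-induction cannot relate them. Each must come from a catalyst, a reagent or the chiral pool, except the pair C10/C13, which faces across the E-C11=C12 alkene.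

The hardest element is the acyclic all-carbon quaternary C10. It carries two nearly equal alkenyl groups (vinyl and the E-alkenyl C11) and sits in the middle of the chain, where the two halves have to be joined. C3, C7, C16 and C20 are one repeated motif: a CH(CH3) between an sp2 carbon and a CH2CH2 unit, always with the same sense. The ring alkene lies towards the gem-dimethyl carbon (C6=C1a), the side to which a 3,3-dimethylcyclohexanone does not enolise.

The skipped dienes, the 1,1-disubstituted alkenes and the allylic C–H stereocentres rule out strong acid, hydrogenation and strong base on the assembled skeleton.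

The feature that makes the key step possible is the array vinyl–C10(quaternary)–C11H=C12H–C13H(CH3). The vinyl group on C10 is the transposed double bond of a γ,γ-disubstituted allyl unit that has added through C10 to a carbonyl carbon C11. The C11=C12 alkene with the C13 methyl is the transposed double bond of an SN2' methylation. A temporary oxygen on C11 can therefore tie C10 to C13.

## Retrosynthesis

**C13–CH3 (26 ⇒ 25).** The bond between C13 and its methyl group is cut, the alkene moves back to C12=C13 and C11 receives a picolinate. A methyl–copper anti-SN2' substitution then makes C13 and the E-alkene from the C11 centre. This is preferred over cutting C13–C14 because the methyl nucleophile is the most reliable one for this substitution. The right half can then arrive as an aldehyde, not as an alkyl metal that would have to be made next to two 1,1-disubstituted alkenes. Precursor 25 replaces the remote C10/C13 pair by the adjacent pair C10/C11. The forward reaction must run anti, at the γ-carbon, and through one conformer.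

**C10–C11 (24 ⇒ 12 + 22, key step).** Alcohol 24 (the parent of 25) is cut between C10 and C11 into the (E)-γ,γ-disubstituted allylboronate 12 (17 carbons) and the enal 22 (16 carbons). This cut divides the molecule almost in half. It makes the quaternary centre in the fragment union and uses the vinyl group as the natural by-product of allyl transposition. An olefination at C11=C12 would need C10 and C13 to be made separately. The forward reaction must give one of four C10/C11 stereoisomers: the E geometry of 12 fixes the relative configuration, and a chiral acid the absolute one.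

**C11–C13 of the enal (22 ⇒ 21 ⇒ 20).** The enal is cut at C12=C13 (a two-carbon formyl ylide) and aldehyde 21 at C13–C14 (CO/H2 on the vinyl group of 20). Hydroformylation is the one reagent class that distinguishes the monosubstituted alkene from the two 1,1-disubstituted alkenes of 20.

**C16–C17 (20 ⇒ 18).** Triene 20 is cut between C16 and C17 into an internal alkenyl metal (from alkyne 18 by Markovnikov hydroalumination, 19) and a crotyl electrophile. SN2' attack makes the C16 methyl stereocentre, the C17 methylene and the vinyl group in one operation. The alternative, alkylation α to a C17 ketone followed by methylenation, costs more steps and passes through an epimerisable ketone.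

**C20 from the chiral pool (18 ⇒ 17 ⇒ 15 ⇒ 14 ⇒ 13).** The alkyne comes from aldehyde 17 by one-carbon homologation, and 17 from diene 15 by cleaving the trisubstituted alkene (via epoxide 16). Diene 15 comes from ketone 14 by methylenation, and 14 from (R)-β-citronellene 13 by Wacker oxidation. The citronellene centre is C20 unchanged, its vinyl group becomes the isopropenyl group, and its prenyl end becomes C17.

**C9–C10 and the allylboron unit (12 ⇒ 11 ⇒ 9).** Boronate 12 is the 1,4-hydroboration product of the 2-substituted butadiene 11. This sets the E geometry by mechanism, which a π-allyl-based borylation of an allylic alcohol would not guarantee. Diene 11 is cut at C9–C10 into the alkylborane 10 (from the vinyl group of 9) and a four-carbon 2-halobutadiene.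

**C6–C7 and the ring alkene (9 ⇒ 8 ⇒ 6 ⇒ 5 ⇒ 3).** Diene 9 comes from enol triflate 8 by replacing OTf with H, and 8 from ketone 6. Ketone 6 is cut between C6 and C7 into the enolate equivalent 5 and a crotyl electrophile (branched-selective iridium allylation sets C7). Ketone 3 has a single enolisable position, C6, and its carbonyl carbon is exactly the carbon that must end as the ring CH=. Alkylation, enol triflate formation (through 7) and reduction therefore place both the chain and the alkene without regiochemical choice.

**C3 (3 ⇒ 1).** Ketone 3 is cut at the C3 methyl and one C2 methyl. Asymmetric conjugate addition to 2-methylcyclohex-2-en-1-one 1 and methylation of the enolate 2 do both in one flask.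

## Roads not taken

**Alternative 1:** The most obvious cut is the C11=C12 alkene. The forward step is a Julia–Kocienski olefination of the α-quaternary aldehyde A1 with the tetrazolyl sulfone A2. It was not chosen for three reasons:
- A1 already contains C10, which would need its own asymmetric construction with two nearly equal groups.
- A2 needs C13 from a separate auxiliary sequence.
- The olefination joins a neopentylic aldehyde to a β-branched sulfone, the combination in which rate and E-selectivity are weakest.

Three independent operations would be spent on C10, C13 and the alkene geometry. The chosen plan gets all three from one allylation and one substitution.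

**Alternative 2:** The cut is C10–C11, with C10 formed in the union by a copper–carbene catalysed enantioselective SN2' substitution of the trisubstituted allylic phosphate A3 by the (E)-alkenylaluminium from alkyne A4. It would give the target directly, and it was weighed seriously. It was not chosen for three reasons:
- A4 needs a propargylic C13 stereocentre. The crotyl chemistry used for C16 leaves a vinyl group, not an ethynyl group, so C13 would cost a separate sequence of about five steps.
- Converting a C11=C12 vinyl group into an alkenyl metal by cross-metathesis is blocked, because that vinyl and the C17 methylene form a 1,7-diene that would ring-close.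
- The catalyst would have to set a quaternary hydrocarbon centre in the last step next to an α-branched nucleophile, with no later chance to remove a C10 epimer.

**Alternative 3:** The cut is the ring bond C1a–C2, by a biomimetic cation–olefin cyclisation of the acyclic hydrocarbon A5 (protonation of C1=C2, 6-endo attack of the C6 methylene, loss of a proton from C1a). It was not chosen for four reasons:
- The two termini of A5 are the same (R,R) unit, so no reagent can select the left one.
- Within one terminus either 1,1-disubstituted alkene can be protonated, which leads to two ring skeletons.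
- The cyclohexyl cation can lose a proton in three directions, one of which destroys C7.
- The doubly allylic C10 array does not survive strong acid.

The chosen plan fixes the ring alkene by an enol triflate and uses the repeated motif only in the sense that C7 and C16 are made by the same kind of crotyl transfer.

Key step: step 15

## Route

Step 1
Reactants: 1 2-methylcyclohex-2-en-1-one
Product: 3 (3R)-2,2,3-trimethylcyclohexan-1-one, via bromomagnesium enolate 2 (not isolated)
Conditions: MeMgBr, Cu(OTf)2 (3 mol %), chiral hydroxyalkyl imidazolium salt (carbene precursor, 4 mol %), Et2O, −30 °C; then MeI, DMPU, −30 °C to rt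
Reagents that add atoms: methylmagnesium bromide C[Mg]Br; iodomethane CI
Why: Copper-catalysed asymmetric conjugate addition of the Grignard reagent to the α-substituted enone sets C3 (R) under control of the chiral carbene ligand. The tetrasubstituted magnesium enolate 2 is then C-methylated at the carbon that becomes the gem-dimethyl C2, which leaves C6 as the only enolisable position of 3.

Step 2
Reactants: 3 (3R)-2,2,3-trimethylcyclohexan-1-one
Product: 5 trimethyl{[(5R)-5,6,6-trimethylcyclohex-1-en-1-yl]oxy}silane, via lithium enolate 4 (not isolated)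
Conditions: LDA, THF, −78 °C; then Me3SiCl, −78 °C to rt
Reagents that add atoms: chlorotrimethylsilane C[Si](C)(C)Cl
Why: Deprotonation can occur only at C6 because C2 is quaternary, so O-silylation gives a single enol ether regioisomer and C3 is untouched.

Step 3
Reactants: 5 trimethyl{[(5R)-5,6,6-trimethylcyclohex-1-en-1-yl]oxy}silane
Product: 6 (3R,6RS)-6-[(2R)-but-3-en-2-yl]-2,2,3-trimethylcyclohexan-1-one
Conditions: [Ir(cod)Cl]2 (2 mol %), BINOL-derived bis(1-phenylethyl)phosphoramidite (4 mol %, antipode chosen for 7R), CsF, ZnF2 (cat.), (E)-but-2-en-1-yl methyl carbonate, DME, 50 °C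
Reagents that add atoms: (E)-but-2-en-1-yl methyl carbonate C/C=C/COC(=O)OC
Why: Iridium-catalysed branch-selective allylic alkylation of a fluoride-activated silyl enol ether: the enolate attacks the methyl-bearing terminus of the allyl–iridium intermediate, so C7 receives CH3, H and a vinyl group. C7 (R) is set by the ligand because the ring centre C3 is too remote to interfere, and the new C6 centre is erased in step 4.

Step 4
Reactants: 6 (3R,6RS)-6-[(2R)-but-3-en-2-yl]-2,2,3-trimethylcyclohexan-1-one
Product: 8 (5R)-2-[(2R)-but-3-en-2-yl]-5,6,6-trimethylcyclohex-1-en-1-yl trifluoromethanesulfonate, via potassium enolate 7 (not isolated)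
Conditions: KHMDS, THF, −78 °C; then PhNTf2, −78 °C to rt
Reagents that add atoms: N-phenylbis(trifluoromethanesulfonimide) O=S(=O)(N(c1ccccc1)S(=O)(=O)C(F)(F)F)C(F)(F)F
Why: The only α-hydrogen left is at C6, so enolisation and O-triflation give the tetrasubstituted enol triflate regiospecifically, as with other 2,2,6-trialkylcyclohexanones. The C7 hydrogen is not acidic, so C7 keeps its configuration.

Step 5
Reactants: 8 (5R)-2-[(2R)-but-3-en-2-yl]-5,6,6-trimethylcyclohex-1-en-1-yl trifluoromethanesulfonate
Product: 9 (4R)-1-[(2R)-but-3-en-2-yl]-3,3,4-trimethylcyclohex-1-ene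
Conditions: Pd(OAc)2 (5 mol %), PPh3, HCO2H, Bu3N, DMF, 60 °C
Reagents that add atoms: none
Why: Palladium-catalysed formate reduction of an enol triflate replaces OTf by H without moving the double bond. This places the ring alkene between C6 and C1a, next to the gem-dimethyl carbon, as the target requires.

Step 6
Reactants: 9 (4R)-1-[(2R)-but-3-en-2-yl]-3,3,4-trimethylcyclohex-1-ene
Product: 11 (4R)-3,3,4-trimethyl-1-[(2R)-5-methylidenehept-6-en-2-yl]cyclohex-1-ene, via B-alkyl-9-borabicyclononane 10 (not isolated)
Conditions: 9-BBN, THF, 0 °C to rt; then 2-chlorobuta-1,3-diene, Pd(OAc)2 (3 mol %), SPhos, aq. K3PO4, THF, 40 °C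
Reagents that add atoms: 2-chlorobuta-1,3-diene C=CC(Cl)=C
Why: 9-BBN hydroborates the monosubstituted vinyl group anti-Markovnikov and leaves the hindered trisubstituted ring alkene. B-alkyl Suzuki–Miyaura coupling of 10 with the alkenyl chloride then forms C9–C10 and installs the 2-substituted buta-1,3-diene.

Step 7
Reactants: 11 (4R)-3,3,4-trimethyl-1-[(2R)-5-methylidenehept-6-en-2-yl]cyclohex-1-ene
Product: 12 4,4,5,5-tetramethyl-2-{(2E,6R)-3-methyl-6-[(4R)-3,3,4-trimethylcyclohex-1-en-1-yl]hept-2-en-1-yl}-1,3,2-dioxaborolane
Conditions: Ni(cod)2 (2.5 mol %), PCy3 (2.5 mol %), pinacolborane, toluene, rt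
Reagents that add atoms: pinacolborane CC1(C)OBOC1(C)C
Why: Nickel-catalysed 1,4-hydroboration of a 2-substituted 1,3-diene through its s-cis complex delivers H to the methylene on C10 and boron to the remote terminus. The new C10 methyl and the CH2B group are therefore cis and the chain is trans to CH2B (E), the geometry that decides the C10/C11 relationship in step 15.

Step 8
Reactants: 13 (3R)-3,7-dimethylocta-1,6-diene
Product: 14 (3R)-3,7-dimethyloct-6-en-2-one
Conditions: PdCl2 (10 mol %), CuCl, O2 (1 atm), DMF/H2O, rt
Reagents that add atoms: water O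
Why: Wacker oxidation selects the monosubstituted alkene over the trisubstituted one and gives the methyl ketone. The allylic centre (future C20) is not enolised under these near-neutral conditions.

Step 9
Reactants: 14 (3R)-3,7-dimethyloct-6-en-2-one
Product: 15 (3R)-2,3,7-trimethylocta-1,6-diene
Conditions: Zn, CH2Br2, TiCl4, THF/CH2Cl2, 0 °C to rt
Reagents that add atoms: dibromomethane BrCBr
Why: Takai–Lombardo methylenation is non-basic, so the α-stereocentre of the methyl ketone is not epimerised. The ketone carbon becomes C21 of the isopropenyl group.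

Step 10
Reactants: 15 (3R)-2,3,7-trimethylocta-1,6-diene
Product: 17 (4R)-4,5-dimethylhex-5-enal, via trisubstituted epoxide 16 (not isolated)
Conditions: mCPBA (1 equiv), CH2Cl2, −20 °C; then H5IO6, THF/H2O, 0 °C
Reagents that add atoms: 3-chloroperbenzoic acid OOC(=O)c1cccc(Cl)c1
Why: The peracid epoxidises the electron-rich trisubstituted alkene markedly faster than the 1,1-disubstituted one. Periodic acid then cleaves the epoxide, through the diol, to the aldehyde with loss of acetone.

Step 11
Reactants: 17 (4R)-4,5-dimethylhex-5-enal
Product: 18 (5R)-5,6-dimethylhept-6-en-1-yne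
Conditions: dimethyl (1-diazo-2-oxopropyl)phosphonate, K2CO3, MeOH, 0 °C to rt
Reagents that add atoms: dimethyl (1-diazo-2-oxopropyl)phosphonate CC(=O)C(=[N+]=[N-])P(=O)(OC)OC
Why: Seyferth–Gilbert homologation with the Ohira–Bestmann reagent converts the aldehyde into the terminal alkyne under mild base. The aldehyde has no α-stereocentre.

Step 12
Reactants: 18 (5R)-5,6-dimethylhept-6-en-1-yne
Product: 20 (3R,7R)-3,7,8-trimethyl-4-methylidenenona-1,8-diene, via alkenylalane 19 (not isolated)
Conditions: Ni(dppp)Cl2 (3 mol %), i-Bu2AlH, THF, 0 to 22 °C; then (E)-but-2-en-1-yl diethyl phosphate, CuCl2·2H2O (1 mol %), chiral sulfonate-bearing imidazolinium salt (1 mol %, antipode chosen for 16R), THF, −15 °C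
Reagents that add atoms: (E)-but-2-en-1-yl diethyl phosphate C/C=C/COP(=O)(OCC)OCC
Why: Nickel-catalysed α-selective hydroalumination places aluminium on the internal alkyne carbon (C17). Copper–carbene catalysed SN2' substitution of the crotyl phosphate by this alkenyl group forms C16–C17 and makes C16 a methyl-bearing stereocentre (R, catalyst control). It also leaves C17 as the 1,1-disubstituted alkene and C14=C15 as a vinyl group.

Step 13
Reactants: 20 (3R,7R)-3,7,8-trimethyl-4-methylidenenona-1,8-diene
Product: 21 (4R,8R)-4,8,9-trimethyl-5-methylidenedec-9-enal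
Conditions: Rh(acac)(CO)2 (0.5 mol %), BIPHEPHOS, CO/H2 (1:1, 10 bar), toluene, 60 °C
Reagents that add atoms: carbon monoxide [C-]#[O+]
Why: Rhodium/bisphosphite hydroformylation is linear-selective and reacts with the monosubstituted alkene far faster than with the two 1,1-disubstituted ones. The bulky ligand and the branched allylic position disfavour the branched rhodium alkyl that could isomerise the skipped diene.

Step 14
Reactants: 21 (4R,8R)-4,8,9-trimethyl-5-methylidenedec-9-enal
Product: 22 (2E,6R,10R)-6,10,11-trimethyl-7-methylidenedodeca-2,11-dienal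
Conditions: Ph3P=CHCHO, toluene, 80 °C
Reagents that add atoms: (triphenylphosphoranylidene)acetaldehyde O=CC=P(c1ccccc1)(c1ccccc1)c1ccccc1
Why: Wittig reaction with the stabilised formylmethylene ylide gives the (E)-enal. Aldehyde 21 has no α-stereocentre.

Step 15
Reactants: 12 4,4,5,5-tetramethyl-2-{(2E,6R)-3-methyl-6-[(4R)-3,3,4-trimethylcyclohex-1-en-1-yl]hept-2-en-1-yl}-1,3,2-dioxaborolane; 22 (2E,6R,10R)-6,10,11-trimethyl-7-methylidenedodeca-2,11-dienal
Product: 24 (3S,4R,5E,9R,13R)-3,9,13,14-tetramethyl-10-methylidene-3-{(3R)-3-[(4R)-3,3,4-trimethylcyclohex-1-en-1-yl]butyl}pentadeca-1,5,14-trien-4-ol, via pinacol borate ester 23 (not isolated)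
Conditions: (S)-TRIP (3,3'-bis(2,4,6-triisopropylphenyl)-1,1'-binaphthyl-2,2'-diyl hydrogen phosphate, 5 mol %), 4 Å MS, toluene, 0 °C to rt; then aq. NaHCO3
Reagents that add atoms: none
Why: Brønsted-acid-catalysed carbonyl allylboration: the phosphoric acid activates the boronate, and the aldehyde carbon C11 bonds to the γ-carbon C10 through a closed six-membered chair transition state with allylic transposition, so C10 becomes quaternary and the former C=C–CH2B unit becomes the vinyl group. The closest known reaction type is the chiral phosphoric acid catalysed addition of γ,γ-disubstituted pinacol allylboronates to aldehydes, which gives homoallylic alcohols next to an all-carbon quaternary centre. No ring is closed. The relative configuration C10/C11 follows from the chair: the substituent trans to CH2B (the C9 chain) is equatorial and ends anti to OH, and the cis substituent (CH3) ends syn, so the E geometry of 12 allows only the 10S,11R/10R,11S pair. The absolute sense is set by the catalyst: (S)-TRIP, the antipode of the acid that directs allyl groups to the Re face of aldehydes, should give attack on the Si face of C11 and hence 11R and 10S. The step needs 1,2- over 1,4-addition and γ- over α-attack, both secured by the closed transition state, and a face selection independent of C7, C16 and C20, which are all at least three atoms from the reacting carbons. The C11 oxygen is not part of the target; it is the relay that carries the configuration of C10 to C13 in step 17.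

Step 16
Reactants: 24 (3S,4R,5E,9R,13R)-3,9,13,14-tetramethyl-10-methylidene-3-{(3R)-3-[(4R)-3,3,4-trimethylcyclohex-1-en-1-yl]butyl}pentadeca-1,5,14-trien-4-ol
Product: 25 (3S,4R,5E,9R,13R)-3,9,13,14-tetramethyl-10-methylidene-3-{(3R)-3-[(4R)-3,3,4-trimethylcyclohex-1-en-1-yl]butyl}pentadeca-1,5,14-trien-4-yl pyridine-2-carboxylate
Conditions: pyridine-2-carboxylic acid, DCC, DMAP (cat.), CH2Cl2, rt
Reagents that add atoms: pyridine-2-carboxylic acid OC(=O)c1ccccn1
Why: Steglich esterification installs a chelating leaving group on the hindered allylic alcohol without forming the alkoxide, which avoids an anionic oxy-Cope rearrangement of this 3-hydroxy-1,5-diene. No stereocentre is touched.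

Step 17
Reactants: 25 (3S,4R,5E,9R,13R)-3,9,13,14-tetramethyl-10-methylidene-3-{(3R)-3-[(4R)-3,3,4-trimethylcyclohex-1-en-1-yl]butyl}pentadeca-1,5,14-trien-4-yl pyridine-2-carboxylate
Product: 26 (4R)-1-[(2R,5S,6E,8S,11R,15R)-5-ethenyl-5,8,11,15,16-pentamethyl-12-methylideneheptadeca-6,16-dien-2-yl]-3,3,4-trimethylcyclohex-1-ene
Conditions: MeMgBr, CuBr·SMe2 (20 mol %), THF, −40 to 0 °C
Reagents that add atoms: methylmagnesium bromide C[Mg]Br
Why: Copper-mediated anti-SN2' substitution of the allylic picolinate: methyl attacks C13 anti to the leaving group from the conformer in which the C11–H eclipses the alkene, because allylic 1,3-strain keeps the quaternary C10 out of the inside position. This gives the E-C11=C12 alkene and transfers 11R to 13S. Attack at C11 itself is blocked because that carbon is neopentylic.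

## Compound list

1 | 2-methylcyclohex-2-en-1-one | CC1=CCCCC1=O | starting material
2 | bromomagnesium (3R)-2,3-dimethylcyclohex-1-en-1-olate | CC1=C(O[Mg]Br)CCC[C@H]1C | intermediate (not isolated)
3 | (3R)-2,2,3-trimethylcyclohexan-1-one | CC1(C)[C@H](C)CCCC1=O | intermediate
4 | lithium (5R)-5,6,6-trimethylcyclohex-1-en-1-olate | CC1(C)[C@H](C)CCC=C1O[Li] | intermediate (not isolated)
5 | trimethyl{[(5R)-5,6,6-trimethylcyclohex-1-en-1-yl]oxy}silane | CC1(C)[C@H](C)CCC=C1O[Si](C)(C)C | intermediate
6 | (3R,6RS)-6-[(2R)-but-3-en-2-yl]-2,2,3-trimethylcyclohexan-1-one | CC1(C)[C@H](C)CCC([C@H](C)C=C)C1=O | intermediate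
7 | potassium (5R)-2-[(2R)-but-3-en-2-yl]-5,6,6-trimethylcyclohex-1-en-1-olate | CC1(C)[C@H](C)CCC([C@H](C)C=C)=C1O[K] | intermediate (not isolated)
8 | (5R)-2-[(2R)-but-3-en-2-yl]-5,6,6-trimethylcyclohex-1-en-1-yl trifluoromethanesulfonate | CC1(C)[C@H](C)CCC([C@H](C)C=C)=C1OS(=O)(=O)C(F)(F)F | intermediate
9 | (4R)-1-[(2R)-but-3-en-2-yl]-3,3,4-trimethylcyclohex-1-ene | CC1(C)[C@H](C)CCC([C@H](C)C=C)=C1 | intermediate
10 | 9-{(3R)-3-[(4R)-3,3,4-trimethylcyclohex-1-en-1-yl]butyl}-9-borabicyclo[3.3.1]nonane | CC1(C)[C@H](C)CCC([C@H](C)CCB2C3CCCC2CCC3)=C1 | intermediate (not isolated)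
11 | (4R)-3,3,4-trimethyl-1-[(2R)-5-methylidenehept-6-en-2-yl]cyclohex-1-ene | CC1(C)[C@H](C)CCC([C@H](C)CCC(=C)C=C)=C1 | intermediate
12 | 4,4,5,5-tetramethyl-2-{(2E,6R)-3-methyl-6-[(4R)-3,3,4-trimethylcyclohex-1-en-1-yl]hept-2-en-1-yl}-1,3,2-dioxaborolane | CC1(C)[C@H](C)CCC([C@H](C)CC/C(C)=C/CB2OC(C)(C)C(C)(C)O2)=C1 | intermediate
13 | (3R)-3,7-dimethylocta-1,6-diene, (R)-β-citronellene | C=C[C@H](C)CCC=C(C)C | starting material
14 | (3R)-3,7-dimethyloct-6-en-2-one | CC(=O)[C@H](C)CCC=C(C)C | intermediate
15 | (3R)-2,3,7-trimethylocta-1,6-diene | CC(=C)[C@H](C)CCC=C(C)C | intermediate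
16 | (3RS)-3-[(3R)-3,4-dimethylpent-4-en-1-yl]-2,2-dimethyloxirane | CC(=C)[C@H](C)CCC1OC1(C)C | intermediate (not isolated)
17 | (4R)-4,5-dimethylhex-5-enal | CC(=C)[C@H](C)CCC=O | intermediate
18 | (5R)-5,6-dimethylhept-6-en-1-yne | CC(=C)[C@H](C)CCC#C | intermediate
19 | [(5R)-5,6-dimethylhepta-1,6-dien-2-yl]bis(2-methylpropyl)alumane | CC(=C)[C@H](C)CCC(=C)[Al](CC(C)C)CC(C)C | intermediate (not isolated)
20 | (3R,7R)-3,7,8-trimethyl-4-methylidenenona-1,8-diene | CC(=C)[C@H](C)CCC(=C)[C@H](C)C=C | intermediate
21 | (4R,8R)-4,8,9-trimethyl-5-methylidenedec-9-enal | CC(=C)[C@H](C)CCC(=C)[C@H](C)CCC=O | intermediate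
22 | (2E,6R,10R)-6,10,11-trimethyl-7-methylidenedodeca-2,11-dienal | CC(=C)[C@H](C)CCC(=C)[C@H](C)CC/C=C/C=O | intermediate
23 | pinacol borate ester of 24 | C=C[C@@](C)([C@H](OB2OC(C)(C)C(C)(C)O2)/C=C/CC[C@@H](C)C(=C)CC[C@@H](C)C(=C)C)CC[C@@H](C)C1=CC(C)(C)[C@H](C)CC1 | intermediate (not isolated)
24 | (3S,4R,5E,9R,13R)-3,9,13,14-tetramethyl-10-methylidene-3-{(3R)-3-[(4R)-3,3,4-trimethylcyclohex-1-en-1-yl]butyl}pentadeca-1,5,14-trien-4-ol | C=C[C@@](C)([C@H](O)/C=C/CC[C@@H](C)C(=C)CC[C@@H](C)C(=C)C)CC[C@@H](C)C1=CC(C)(C)[C@H](C)CC1 | intermediate
25 | (3S,4R,5E,9R,13R)-3,9,13,14-tetramethyl-10-methylidene-3-{(3R)-3-[(4R)-3,3,4-trimethylcyclohex-1-en-1-yl]butyl}pentadeca-1,5,14-trien-4-yl pyridine-2-carboxylate | C=C[C@@](C)([C@H](OC(=O)c2ccccn2)/C=C/CC[C@@H](C)C(=C)CC[C@@H](C)C(=C)C)CC[C@@H](C)C1=CC(C)(C)[C@H](C)CC1 | intermediate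
26 | (4R)-1-[(2R,5S,6E,8S,11R,15R)-5-ethenyl-5,8,11,15,16-pentamethyl-12-methylideneheptadeca-6,16-dien-2-yl]-3,3,4-trimethylcyclohex-1-ene | C=C[C@@](C)(/C=C/[C@@H](C)CC[C@@H](C)C(=C)CC[C@@H](C)C(=C)C)CC[C@@H](C)C1=CC(C)(C)[C@H](C)CC1 | target

## Step count and least certain steps

Total: 17 steps. Longest linear sequence: 10 steps (steps 1–7 then 15–17; the branch from 13, steps 8–14 then 15–17, is equally long).

**Step 15 (key step).** The hindered γ,γ-disubstituted boronate may add slowly to the enal, and the chiral acid may discriminate the aldehyde faces poorly or in the opposite sense. Any E/Z leakage in 12 from step 7 would appear as the C10 epimer. The catalyst antipode can be exchanged, but if catalyst control is inadequate the fallback changes the allyl metal. It sets out from 9 and comes back at 24, and it also bypasses steps 6 and 7: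
- Hydroboration of 9 (through 10) and B-alkyl Suzuki–Miyaura coupling with (E)-3-iodobut-2-en-1-ol would give (2E,6R)-3-methyl-6-[(4R)-3,3,4-trimethylcyclohex-1-en-1-yl]hept-2-en-1-ol F1, with the geometry fixed by the iodide.
- N-Chlorosuccinimide/dimethyl sulfide would give the allylic chloride (4R)-1-[(2R,5E)-7-chloro-5-methylhept-5-en-2-yl]-3,3,4-trimethylcyclohex-1-ene F2.
- HSiCl3, CuCl and i-Pr2NEt would give trichloro{(2E,6R)-3-methyl-6-[(4R)-3,3,4-trimethylcyclohex-1-en-1-yl]hept-2-en-1-yl}silane F3.
- A chiral bisphosphoramide Lewis base would catalyse the addition of F3 to 22 through a closed chair at hexacoordinate silicon, with the same E-to-anti correlation, to give 24.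

**Step 12.** The crotyl phosphate carries only a methyl group at its γ-carbon, so enantioface discrimination in the copper-catalysed substitution may be poor. Incomplete α-selectivity in the hydroalumination would give the linear alkenyl isomer. The fallback takes C16 from a stoichiometric chiral reagent; it sets out from 17 and comes back at 20:
- Addition of (E)-crotyl(diisopinocampheyl)borane (antipode chosen for 3R) and oxidative work-up would give (3R,4S,7R)-3,7,8-trimethylnona-1,8-dien-4-ol F4.
- Dess–Martin oxidation buffered with NaHCO3 would give (3R,7R)-3,7,8-trimethylnona-1,8-dien-4-one F5. This ketone must be handled without base because its α-centre is also allylic.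
- Takai–Lombardo methylenation as in step 9 would give 20.

**Step 3.** Fluoride activation of the hindered enol ether may give low conversion, and the small crotyl group may give an insufficient branched-to-linear preference or facial selectivity. The fallback uses substrate control and a sigmatropic shift; it sets out from 3 and comes back at 11, bypassing steps 4 to 6:
- Aldol condensation of the lithium enolate of 3 with acetaldehyde (dehydration via the mesylate, DBU) would give (3R,6E)-6-ethylidene-2,2,3-trimethylcyclohexan-1-one F6.
- Luche reduction (axial hydride attack, away from the axial C2 methyl) would give the cis alcohol (1R,3R,6E)-6-ethylidene-2,2,3-trimethylcyclohexan-1-ol F7.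
- Johnson–Claisen rearrangement with triethyl orthoacetate forms C7–C8 on the face of the oxygen and moves the alkene into the ring, giving ethyl (3R)-3-[(4R)-3,3,4-trimethylcyclohex-1-en-1-yl]butanoate F8.
- LiAlH4 would give (3R)-3-[(4R)-3,3,4-trimethylcyclohex-1-en-1-yl]butan-1-ol F9.
- PPh3/I2/imidazole would give (4R)-1-[(2R)-4-iodobutan-2-yl]-3,3,4-trimethylcyclohex-1-ene F10.
- Zinc insertion and Negishi coupling with 2-chlorobuta-1,3-diene would give 11.

## Further compounds

F1 | step 15 | (2E,6R)-3-methyl-6-[(4R)-3,3,4-trimethylcyclohex-1-en-1-yl]hept-2-en-1-ol | CC1(C)[C@H](C)CCC([C@H](C)CC/C(C)=C/CO)=C1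
F2 | step 15 | (4R)-1-[(2R,5E)-7-chloro-5-methylhept-5-en-2-yl]-3,3,4-trimethylcyclohex-1-ene | CC1(C)[C@H](C)CCC([C@H](C)CC/C(C)=C/CCl)=C1
F3 | step 15 | trichloro{(2E,6R)-3-methyl-6-[(4R)-3,3,4-trimethylcyclohex-1-en-1-yl]hept-2-en-1-yl}silane | CC1(C)[C@H](C)CCC([C@H](C)CC/C(C)=C/C[Si](Cl)(Cl)Cl)=C1
F4 | step 12 | (3R,4S,7R)-3,7,8-trimethylnona-1,8-dien-4-ol | CC(=C)[C@H](C)CC[C@H](O)[C@H](C)C=C
F5 | step 12 | (3R,7R)-3,7,8-trimethylnona-1,8-dien-4-one | CC(=C)[C@H](C)CCC(=O)[C@H](C)C=C
F6 | step 3 | (3R,6E)-6-ethylidene-2,2,3-trimethylcyclohexan-1-one | CC1(C)[C@H](C)CC/C(=C\C)C1=O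
F7 | step 3 | (1R,3R,6E)-6-ethylidene-2,2,3-trimethylcyclohexan-1-ol | CC1(C)[C@H](C)CC/C(=C\C)[C@@H]1O
F8 | step 3 | ethyl (3R)-3-[(4R)-3,3,4-trimethylcyclohex-1-en-1-yl]butanoate | CC1(C)[C@H](C)CCC([C@H](C)CC(=O)OCC)=C1
F9 | step 3 | (3R)-3-[(4R)-3,3,4-trimethylcyclohex-1-en-1-yl]butan-1-ol | CC1(C)[C@H](C)CCC([C@H](C)CCO)=C1
F10 | step 3 | (4R)-1-[(2R)-4-iodobutan-2-yl]-3,3,4-trimethylcyclohex-1-ene | CC1(C)[C@H](C)CCC([C@H](C)CCI)=C1
A1 | alternative 1 | (2S,5R)-2-ethenyl-2-methyl-5-[(4R)-3,3,4-trimethylcyclohex-1-en-1-yl]hexanal | C=C[C@@](C)(C=O)CC[C@@H](C)C1=CC(C)(C)[C@H](C)CC1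
A2 | alternative 1 | 1-phenyl-5-{[(2S,5R,9R)-2,5,9,10-tetramethyl-6-methylideneundec-10-en-1-yl]sulfonyl}-1H-tetrazole | O=S(=O)(C[C@@H](C)CC[C@@H](C)C(=C)CC[C@@H](C)C(=C)C)c1nnnn1-c1ccccc1
A3 | alternative 2 | diethyl (2E,6R)-3-methyl-6-[(4R)-3,3,4-trimethylcyclohex-1-en-1-yl]hept-2-en-1-yl phosphate | CCOP(=O)(OCC)OC/C=C(\C)CC[C@@H](C)C1=CC(C)(C)[C@H](C)CC1
A4 | alternative 2 | (3S,6R,10R)-3,6,10,11-tetramethyl-7-methylidenedodec-11-en-1-yne | C#C[C@@H](C)CC[C@@H](C)C(=C)CC[C@@H](C)C(=C)C
A5 | alternative 3 | (3R,7R,10S,11E,13S,16R,20R)-10-ethenyl-2,3,7,10,13,16,20,21-octamethyl-6,17-dimethylidenedocosa-1,11,21-triene | C=C[C@@](C)(/C=C/[C@@H](C)CC[C@@H](C)C(=C)CC[C@@H](C)C(=C)C)CC[C@@H](C)C(=C)CC[C@@H](C)C(C)=C
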